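Ring A of the chromone (C4a, C5, C6, C7, C8, C8a) is fully substituted, with oxygen on C5, C7 and C8a and carbon on C4a, C6 and C8. A thermal cyclobutenone/ynol ether benzannulation builds exactly this 1,3,5-trioxygenated arene, so the route cuts C4a–C8a and C5–C6. Heating 3-ethoxy-2,4-dimethylcyclobutenone, itself the [2+2] adduct of methylketene and 1-ethoxypropyne, with ethoxyethyne should give in one operation the benzene ring with both C-methyls, two ethyl-masked oxygens and a single free hydroxyl (future O1) next to the one unsubstituted carbon (C4a). The pyranone ring is then closed through a C18 ynoate, and ether cleavage ends the route.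

Key step: step 2

Remark: the target has no stereocentre. The stereogenic elements met on the way (C4 of cyclobutenone 4, the transient centres of 7 and 9, the enol ether geometry of 14 and 15) are racemic or mixed, and are erased by aromatisation or equilibrated in the acid of step 6.

Step 1
Reactants: 1 propanoyl chloride; 2 1-ethoxyprop-1-yne
Product: 4 3-ethoxy-2,4-dimethylcyclobut-2-en-1-one (racemic), via methylketene 3 (not isolated)
Conditions: Et3N (1.5 equiv), Et2O, 0 °C → rt; 1 (1.3 equiv) added over 4 h
Reagents that add atoms: none
Why: Dehydrochlorination of 1 gives methylketene 3, which undergoes the known ketene–ynol ether [2+2] cycloaddition with the polarised alkyne (methyl-bearing carbon to the ketene carbonyl carbon, oxygen-bearing carbon to the ketene CHMe carbon), so only the 3-ethoxy regioisomer should form; its single stereocentre (C4) arises as a racemate and is erased later.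

Step 2
Reactants: 4 3-ethoxy-2,4-dimethylcyclobut-2-en-1-one; 5 ethoxyethyne
Product: 10 3,5-diethoxy-2,4-dimethylphenol, via vinylketene 6 (not isolated), via vinylcyclobutenone 7 (not isolated), via dienylketene 8 (not isolated), via cyclohexadienone 9 (not isolated)
Conditions: 5 (3 equiv, in portions), toluene, sealed tube, 90 °C; excess 5 vented, then 110 °C
Reagents that add atoms: none
Why: Thermal conrotatory 4π electrocyclic opening of 4 (breaking C8–C8a, target numbering) should give vinylketene 6, and ethoxyethyne then adds [2+2] across the ketene C=C, its nucleophilic CH carbon (future C4a) bonding to the ketene carbonyl carbon (C8a) and its oxygen-bearing carbon (C5) to the ketene α-carbon (C6), to give vinylcyclobutenone 7. A second 4π opening (breaking C6–C8a) gives dienylketene 8, and ring A closes by thermally allowed disrotatory 6π electrocyclisation that re-forms C8–C8a, giving cyclohexadienone 9, which tautomerises to phenol 10. The closest known reaction type is the Danheiser benzannulation of a cyclobutenone with an alkoxyalkyne. No stereocentre survives, because the quaternary centre of 7 and the CHMe centre of 9 are racemic and are removed by ring opening and aromatisation. The step needs regioselectivity in the [2+2] event, which the polarisation of the ynol ether secures (electron-rich CH terminus to the electrophilic ketene carbon), and any dienylketene of unproductive geometry can revert through 7. The first stage is held at 90 °C because ethoxyethyne fragments to ketene and ethene at higher temperature, and the final heating is done only after the excess alkyne has been removed.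

Step 3
Reactants: 11 1-heptadecyne
Product: 13 methyl octadec-2-ynoate, via lithium heptadecynide 12 (not isolated)
Conditions: n-BuLi (1.05 equiv), THF, −78 °C; then ClCO2Me, −78 °C → rt
Reagents that add atoms: methyl chloroformate, COC(=O)Cl
Why: Deprotonation of the terminal alkyne by n-BuLi and C-acylation of the lithium acetylide with methyl chloroformate is the standard alkoxycarbonylation of a 1-alkyne; no stereocentre is formed.

Step 4
Reactants: 10 3,5-diethoxy-2,4-dimethylphenol; 13 methyl octadec-2-ynoate
Product: 14 methyl 3-(3,5-diethoxy-2,4-dimethylphenoxy)octadec-2-enoate (2E/2Z mixture, 2E expected to predominate)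
Conditions: Cs2CO3 (0.3 equiv), DMF, 80 °C
Reagents that add atoms: none
Why: Oxa-Michael (conjugate) addition of the phenoxide of 10 to the β-carbon of the ynoate, the first stage of the Ruhemann chromone synthesis; protonation of the vinyl anion by further phenol turns the base over, and the mixed alkene geometry does not matter because step 6 equilibrates it.

Step 5
Reactants: 14 methyl 3-(3,5-diethoxy-2,4-dimethylphenoxy)octadec-2-enoate
Product: 15 3-(3,5-diethoxy-2,4-dimethylphenoxy)octadec-2-enoic acid (2E/2Z mixture)
Conditions: LiOH (3 equiv), THF/MeOH/H2O, 40 °C; then aq. HCl, 0 °C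
Reagents that add atoms: lithium hydroxide (its oxygen becomes the carboxyl OH), [Li+].[OH-]
Why: Saponification of the methyl ester by acyl–oxygen cleavage; the β-carbon is shielded by the pentadecyl chain and deactivated by the aryloxy donor, so displacement of the phenoxide should not compete, and the aryl ethyl ethers are inert to base.

Step 6
Reactants: 15 3-(3,5-diethoxy-2,4-dimethylphenoxy)octadec-2-enoic acid
Product: 16 5,7-diethoxy-6,8-dimethyl-2-pentadecyl-4H-chromen-4-one
Conditions: Eaton's reagent (P2O5 in MeSO3H, as solvent), rt → 50 °C
Reagents that add atoms: none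
Why: Intramolecular Friedel–Crafts acylation (second stage of the Ruhemann chromone synthesis): the medium activates the carboxyl group and interconverts the E and Z enol ethers by reversible C-protonation, so both isomers should funnel into acylation at C4a, the only free ring carbon, which lies ortho or para to all three oxygen donors.

Step 7
Reactants: 16 5,7-diethoxy-6,8-dimethyl-2-pentadecyl-4H-chromen-4-one
Product: 17 5,7-dihydroxy-6,8-dimethyl-2-pentadecyl-4H-chromen-4-one (target)
Conditions: BBr3 (6 equiv), CH2Cl2, −78 °C → rt; then H2O
Reagents that add atoms: none
Why: BBr3-mediated aryl ether cleavage: boron complexes each ethoxy oxygen and bromide removes the ethyl group by SN2, with the peri carbonyl assisting at C5, while the γ-pyrone ring, the C-methyl groups and the alkyl chain do not react; hydrolysis of the aryl borates on work-up should give the target.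

Compound list
1 | propanoyl chloride | CCC(=O)Cl | starting material
2 | 1-ethoxyprop-1-yne | CCOC#CC | starting material
3 | methylketene (prop-1-en-1-one) | CC=C=O | intermediate (not isolated)
4 | 3-ethoxy-2,4-dimethylcyclobut-2-en-1-one (racemic) | O=C1C(C)C(OCC)=C1C | intermediate
5 | ethoxyethyne | CCOC#C | starting material
6 | 3-ethoxy-2-methylpenta-1,3-dien-1-one (vinylketene; C3=C4 geometry immaterial, 3Z if the ring methyl rotates outward) | CC=C(OCC)C(C)=C=O | intermediate (not isolated)
7 | 3-ethoxy-4-(1-ethoxyprop-1-en-1-yl)-4-methylcyclobut-2-en-1-one (racemic; propenyl geometry immaterial) | CC=C(OCC)C1(C)C(=O)C=C1OCC | intermediate (not isolated)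
8 | (3E)-3,5-diethoxy-4-methylhepta-1,3,5-trien-1-one (dienylketene; C5=C6 geometry immaterial) | O=C=C/C(OCC)=C(C)\C(OCC)=CC | intermediate (not isolated)
9 | 3,5-diethoxy-4,6-dimethylcyclohexa-2,4-dien-1-one (racemic) | O=C1C=C(OCC)C(C)=C(OCC)C1C | intermediate (not isolated)
10 | 3,5-diethoxy-2,4-dimethylphenol | Oc1cc(OCC)c(C)c(OCC)c1C | intermediate
11 | 1-heptadecyne | CCCCCCCCCCCCCCCC#C | starting material
12 | lithium heptadec-1-yn-1-ide | CCCCCCCCCCCCCCCC#C[Li] | intermediate (not isolated)
13 | methyl octadec-2-ynoate | CCCCCCCCCCCCCCCC#CC(=O)OC | intermediate
14 | methyl 3-(3,5-diethoxy-2,4-dimethylphenoxy)octadec-2-enoate (2E/2Z mixture) | CCCCCCCCCCCCCCCC(Oc1cc(OCC)c(C)c(OCC)c1C)=CC(=O)OC | intermediate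
15 | 3-(3,5-diethoxy-2,4-dimethylphenoxy)octadec-2-enoic acid (2E/2Z mixture) | CCCCCCCCCCCCCCCC(Oc1cc(OCC)c(C)c(OCC)c1C)=CC(=O)O | intermediate
16 | 5,7-diethoxy-6,8-dimethyl-2-pentadecyl-4H-chromen-4-one | CCCCCCCCCCCCCCCc1cc(=O)c2c(OCC)c(C)c(OCC)c(C)c2o1 | intermediate
17 | 5,7-dihydroxy-6,8-dimethyl-2-pentadecyl-4H-chromen-4-one | CCCCCCCCCCCCCCCc1cc(=O)c2c(O)c(C)c(O)c(C)c2o1 | target

Total step count: 7. Longest linear sequence: 6 steps (steps 1, 2, 4, 5, 6, 7); step 3 is a one-step side branch.

Steps most likely to fail

Step 2 (key step). The 4π opening of 4 may be slowed by the vinylogous-ester stabilisation of the ring. At the temperature then needed, the ynol ether could be lost by retro-ene fragmentation, and the phenol already formed could be acylated by unreacted vinylketene. The fallback sets out from ethoxyethyne 5 and comes back to the route at vinylketene 6, and through it at phenol 10. It makes the vinylketene without any electrocyclic opening, by the known 1,4-dehydrochlorination of an α,β-unsaturated acid chloride. Purchased ethyl 2-methyl-3-oxopentanoate F1 is converted with HC(OEt)3 and catalytic H2SO4 in EtOH into ethyl 3-ethoxy-2-methylpent-2-enoate F2. Saponification with NaOH in aqueous EtOH gives sodium 3-ethoxy-2-methylpent-2-enoate F3, kept as the salt to spare the enol ether. (COCl)2 in CH2Cl2 at 0 °C then gives 3-ethoxy-2-methylpent-2-enoyl chloride F4. Slow addition of F4 to Et3N and 5 in Et2O at 0 °C to rt removes a γ-hydrogen and chloride to give 6, which 5 traps at once as 7. After removal of excess 5, warming in toluene carries 7 through 8 and 9 to 10.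

Step 4. Conjugate addition of the ortho-substituted, electron-rich phenoxide to a β-alkyl ynoate may be slow, so that base-induced isomerisation of the ynoate to allenoate and dienoate takes over. The fallback sets out from phenol 10 and comes back at chromone 16, so it also replaces steps 3, 5 and 6. It builds the pyranone from the carbon side. C-acetylation of 10 at its only free position with Ac2O and BF3·OEt2 (Friedel–Crafts acylation, or O-acylation and Fries shift) should give 1-(2,4-diethoxy-6-hydroxy-3,5-dimethylphenyl)ethan-1-one F5. Its dianion, formed with LiN(SiMe3)2 (3 equiv) in THF at −78 °C, is C-acylated with hexadecanoyl chloride (CCCCCCCCCCCCCCCC(=O)Cl) in a Claisen-type condensation to give 1-(2,4-diethoxy-6-hydroxy-3,5-dimethylphenyl)octadecane-1,3-dione F6. Cyclodehydration with catalytic H2SO4 in AcOH then closes the pyranone to 16.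

Step 1. Methylketene may dimerise or oligomerise in the presence of amine and acid chloride faster than it is captured by the ynol ether. The fallback sets out from 1-ethoxyprop-1-yne 2 and comes back at cyclobutenone 4. Compound 2 is heated alone (neat or in toluene, sealed tube, about 120 °C). Retro-ene fragmentation releases methylketene 3 and ethene slowly and without amine, and each ketene molecule is formed in a large excess of the ynol ether, which captures it as 4. This is the classical thermal route from 1-alkoxyalkynes to 3-alkoxycyclobutenones; no further compound is made (F0).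

Further compounds
F1 | step 2 | ethyl 2-methyl-3-oxopentanoate (racemic, purchased) | CCOC(=O)C(C)C(=O)CC
F2 | step 2 | ethyl 3-ethoxy-2-methylpent-2-enoate (E/Z mixture) | CCOC(=O)C(C)=C(CC)OCC
F3 | step 2 | sodium 3-ethoxy-2-methylpent-2-enoate (E/Z mixture) | [Na+].[O-]C(=O)C(C)=C(CC)OCC
F4 | step 2 | 3-ethoxy-2-methylpent-2-enoyl chloride (E/Z mixture) | ClC(=O)C(C)=C(CC)OCC
F5 | step 4 | 1-(2,4-diethoxy-6-hydroxy-3,5-dimethylphenyl)ethan-1-one | CC(=O)c1c(O)c(C)c(OCC)c(C)c1OCC
F6 | step 4 | 1-(2,4-diethoxy-6-hydroxy-3,5-dimethylphenyl)octadecane-1,3-dione | CCCCCCCCCCCCCCCC(=O)CC(=O)c1c(O)c(C)c(OCC)c(C)c1OCC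
F0 | step 1 | none | none
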